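**Retrosynthetic overview**
1. The last bond made is C18–O of the side lactone: a hydroxy tert-butyl ester is closed by a catalyst-controlled ionising lactonisation that sets C18. The side chain comes from Friedel–Crafts acylation of the tetracyclic core with (S)-methylsuccinic anhydride, which supplies C20.
2. Tetracyclic core: the azepine is closed by N4–C5 alkylation; the cyclohexane is closed at C9–C9a by reductive Friedel–Crafts alkylation of a chlorobutyl ketone, with hydride setting C9.
3. The ketone comes from an all-cis lactone acid and (4-chlorobutyl)zinc bromide; the all-cis lactone comes from hydrogenation of a 4-(pyrrol-3-yl)butenolide (sets C12 and C13 from C11).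
4. The butenolide comes from a tetronate triflate and a pyrrol-3-yl boronate; the tetronate comes from Dieckmann closure of an O-propanoyl 3-ethylmalate.
5. C10 and C11 come from dimethyl (R)-malate by Fráter–Seebach ethylation. Ring order: fused lactone, cyclohexane, azepine, side lactone (the pyrrole is bought).

Assumption: dimethyl (R)-malate, the silyl pyrrole boronate, (4-chlorobutyl)zinc bromide (0.5 M in THF) and (S)-methylsuccinic anhydride are bought; polycycle locants follow the usual Stemona numbering (N4; pyrrole C1, C2, C3, C9a; azepine C5 to C9; C10 ethyl; C11 O; C12; C13 methyl; C14 carbonyl; side lactone C18 to C21).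

**Route**

Step 1
Reactants: 1 dimethyl (2R)-2-hydroxybutanedioate
Product: 3 dimethyl (2S,3R)-2-ethyl-3-(propanoyloxy)butanedioate, via lithium alkoxide of ethylmalate 2 (not isolated)
Conditions: LiN(SiMe3)2 (2.1 equiv), THF, −78 to −20 °C; EtI, −78 to −10 °C; then EtCOCl, −78 to 0 °C
Reagents that add atoms: iodoethane, CCI; propanoyl chloride, CCC(=O)Cl
Why: Fráter–Seebach alkylation: the chelated dianion is ethylated anti to the alkoxide (about 9:1), which sets C10 from the malate carbinol C11, and the lithium alkoxide is then O-acylated in the same flask.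

Step 2
Reactants: 3 dimethyl (2S,3R)-2-ethyl-3-(propanoyloxy)butanedioate
Product: 4 methyl (2S)-2-[(2R)-3-hydroxy-4-methyl-5-oxo-2,5-dihydrofuran-2-yl]butanoate
Conditions: LiN(SiMe3)2 (2.2 equiv), THF, −78 to −20 °C; aq HCl
Reagents that add atoms: none
Why: Dieckmann condensation: the propanoate enolate attacks the adjacent α-acyloxy ester (5-exo) to give the 3-methyltetronic acid, whose salt protects C11 from further deprotonation.

Step 3
Reactants: 4 methyl (2S)-2-[(2R)-3-hydroxy-4-methyl-5-oxo-2,5-dihydrofuran-2-yl]butanoate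
Product: 5 methyl (2S)-2-[(2R)-4-methyl-5-oxo-3-(trifluoromethanesulfonyloxy)-2,5-dihydrofuran-2-yl]butanoate
Conditions: Tf2O, i-Pr2NEt, CH2Cl2, −78 °C
Reagents that add atoms: trifluoromethanesulfonic anhydride, O=S(=O)(OS(=O)(=O)C(F)(F)F)C(F)(F)F
Why: O-sulfonylation of the acidic tetronic enol gives the vinyl triflate; the cold hindered amine leaves the γ-hydrogen at C11 alone.

Step 4
Reactants: 5 methyl (2S)-2-[(2R)-4-methyl-5-oxo-3-(trifluoromethanesulfonyloxy)-2,5-dihydrofuran-2-yl]butanoate; 6 3-(4,4,5,5-tetramethyl-1,3,2-dioxaborolan-2-yl)-1-[tri(propan-2-yl)silyl]-1H-pyrrole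
Product: 7 methyl (2S)-2-[(2R)-4-methyl-5-oxo-3-{1-[tri(propan-2-yl)silyl]-1H-pyrrol-3-yl}-2,5-dihydrofuran-2-yl]butanoate
Conditions: Pd(PPh3)4 (5 mol%), CsF, 1,4-dioxane, 60 °C
Reagents that add atoms: none
Why: Suzuki–Miyaura coupling of a tetronate triflate; the N-silyl group fixes the boron at the pyrrole β-carbon (future C1) and anhydrous fluoride is mild enough to keep C11.

Step 5
Reactants: 7 methyl (2S)-2-[(2R)-4-methyl-5-oxo-3-{1-[tri(propan-2-yl)silyl]-1H-pyrrol-3-yl}-2,5-dihydrofuran-2-yl]butanoate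
Product: 8 methyl (2S)-2-[(2S,3S,4S)-4-methyl-5-oxo-3-{1-[tri(propan-2-yl)silyl]-1H-pyrrol-3-yl}oxolan-2-yl]butanoate
Conditions: H2 (20 bar), palladium on carbon (Pd/C), EtOAc, rt
Reagents that add atoms: none
Why: Heterogeneous syn-hydrogenation of the butenolide from the face opposite the bulky C11 substituent puts H12 and H13 cis to H11, giving the all-cis lactone (sets C12 and C13).

Step 6
Reactants: 8 methyl (2S)-2-[(2S,3S,4S)-4-methyl-5-oxo-3-{1-[tri(propan-2-yl)silyl]-1H-pyrrol-3-yl}oxolan-2-yl]butanoate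
Product: 9 (2S)-2-[(2S,3S,4S)-4-methyl-5-oxo-3-{1-[tri(propan-2-yl)silyl]-1H-pyrrol-3-yl}oxolan-2-yl]butanoic acid
Conditions: Me3SnOH, ClCH2CH2Cl, 70 °C; aq HCl work-up
Reagents that add atoms: trimethyltin hydroxide, C[Sn](C)(C)O
Why: Trimethyltin hydroxide ester cleavage is neutral enough to keep the N-silyl group and the α-centres; if the lactone opens it recloses on acidification with C11 unchanged (acyl C–O cleavage).

Step 7
Reactants: 9 (2S)-2-[(2S,3S,4S)-4-methyl-5-oxo-3-{1-[tri(propan-2-yl)silyl]-1H-pyrrol-3-yl}oxolan-2-yl]butanoic acid; 10 (4-chlorobutyl)zinc bromide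
Product: 12 (3S,4S,5S)-5-[(3S)-8-chloro-4-oxooctan-3-yl]-3-methyl-4-{1-[tri(propan-2-yl)silyl]-1H-pyrrol-3-yl}oxolan-2-one, via acid chloride 11 (not isolated)
Conditions: 1-chloro-N,N,2-trimethylprop-1-en-1-amine, CH2Cl2, 0 °C to rt; then 10, Pd(PPh3)4 (5 mol%), THF, 0 °C to rt
Reagents that add atoms: none
Why: Neutral acid chloride formation (Ghosez reagent) followed by Negishi acylation gives the ketone without base, so C10 and the lactone are untouched and the alkyl chloride survives.

Step 8
Reactants: 12 (3S,4S,5S)-5-[(3S)-8-chloro-4-oxooctan-3-yl]-3-methyl-4-{1-[tri(propan-2-yl)silyl]-1H-pyrrol-3-yl}oxolan-2-one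
Product: 15 (9S,10R,11R,12S,13S)-9-(4-chlorobutyl)-10-ethyl-13-methyl N4-H tricyclic lactone (4,5,6,7-tetrahydroindole cis-fused at C11–C12 to the γ-lactone), via desilylated ketone 13 (not isolated), via tertiary carbinol 14 (not isolated)
Conditions: HF·pyridine, THF, 0 °C; then Et3SiH, CF3CO2H, CH2Cl2, −40 to 0 °C
Reagents that add atoms: none
Why: Reductive Friedel–Crafts alkylation: the free pyrrole α-carbon (C9a) adds to the ketone (6-ring), the carbinol ionises to a 2-azafulvenium ion, and silane hydride attacks C9 from the face opposite the pseudo-axial C10 ethyl and the cis-fused lactone, so H9 ends cis to H10, H11 and H12 (sets C9).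

Step 9
Reactants: 15 (9S,10R,11R,12S,13S)-9-(4-chlorobutyl)-10-ethyl-13-methyl N4-H tricyclic lactone
Product: 16 (9S,10R,11R,12S,13S)-tetracyclic core (pyrrolo[1,2-a]azepine fused to the cyclohexane and γ-lactone; C3–H free)
Conditions: NaH (1.1 equiv), NaI (cat.), DMF, 0 °C to rt
Reagents that add atoms: none
Why: Intramolecular SN2 N-alkylation of the pyrrolide (7-exo-tet) closes the azepine through the N4–C5 bond; only a slight excess of base is used so the lactone α-centre C13 is not equilibrated.

Step 10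
Reactants: 16 tetracyclic core; 17 (3S)-3-methyloxolane-2,5-dione
Product: 18 (2S)-2-methyl-4-oxo-4-[(9S,10R,11R,12S,13S)-core-3-yl]butanoic acid
Conditions: Sc(OSO2CF3)3 (10 mol%), MeNO2, 0 °C to rt
Reagents that add atoms: none
Why: Friedel–Crafts acylation at the only free pyrrole α-position (C3); the anhydride is opened at the carbonyl next to CH2 (less hindered), so C20 arrives intact from 17.

Step 11
Reactants: 18 (2S)-2-methyl-4-oxo-4-[(9S,10R,11R,12S,13S)-core-3-yl]butanoic acid
Product: 19 tert-butyl (2S)-2-methyl-4-oxo-4-[(9S,10R,11R,12S,13S)-core-3-yl]butanoate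
Conditions: tert-butyl 2,2,2-trichloroacetimidate, CH2Cl2/cyclohexane, rt
Reagents that add atoms: tert-butyl 2,2,2-trichloroacetimidate, CC(C)(C)OC(=N)C(Cl)(Cl)Cl
Why: Imidate O-alkylation of the acid (self-catalysed) installs an ester that cannot lactonise by acyl transfer during the following reduction.

Step 12
Reactants: 19 tert-butyl (2S)-2-methyl-4-oxo-4-[(9S,10R,11R,12S,13S)-core-3-yl]butanoate
Product: 20 tert-butyl (2S,4RS)-4-hydroxy-2-methyl-4-[(9S,10R,11R,12S,13S)-core-3-yl]butanoate (both C18 epimers)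
Conditions: NaBH4, MeOH/THF, 0 °C to rt; NaHCO3 work-up, used crude
Reagents that add atoms: none
Why: Borohydride reduction of the 2-acylpyrrole ketone under basic conditions, where the acid-labile pyrrolyl carbinol does not ionise and the tert-butyl ester and γ-lactone survive; the C18 ratio is irrelevant.

Step 13
Reactants: 20 tert-butyl (2S,4RS)-4-hydroxy-2-methyl-4-[(9S,10R,11R,12S,13S)-core-3-yl]butanoate
Product: 21 Epibisdehydroneotuberostemonine J
Conditions: 3,3'-bis(2,4,6-triisopropylphenyl)-1,1'-binaphthyl-2,2'-diyl hydrogen phosphate (5 mol%), 5 Å molecular sieves, toluene (0.01 M), −40 °C; Et3N quench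
Reagents that add atoms: none
Why: Proposed new method: stereoconvergent ion-pair lactonisation. Both C18 carbinol epimers are ionised by the chiral phosphoric acid to one planar 2-azafulvenium ion held as a contact ion pair with the chiral phosphate. The tert-butyl ester carbonyl oxygen attacks C18 (5-exo) on the face left open by the anion, forming the C18–O bond and setting 18R (trans to the C20 methyl). The resulting tert-butoxy lactonium ion loses isobutene and returns the proton to the catalyst. The catalyst hand that gives 18R is fixed by one pair of test runs, and low temperature with a weak acid keeps the product lactone from re-ionising. The closest known chemistry is chiral phosphoric acid catalysed enantioconvergent substitution of indolyl and pyrrolyl carbinols through fulvenium-type ion pairs, together with cation-triggered lactonisation of tert-butyl esters.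

**Compound list**
1 | dimethyl (2R)-2-hydroxybutanedioate | COC(=O)C[C@@H](O)C(=O)OC | starting material
2 | dimethyl (2S,3R)-2-ethyl-3-hydroxybutanedioate (present as its lithium alkoxide) | CC[C@H](C(=O)OC)[C@@H](O)C(=O)OC | intermediate
3 | dimethyl (2S,3R)-2-ethyl-3-(propanoyloxy)butanedioate | CC[C@H](C(=O)OC)[C@@H](OC(=O)CC)C(=O)OC | intermediate
4 | methyl (2S)-2-[(2R)-3-hydroxy-4-methyl-5-oxo-2,5-dihydrofuran-2-yl]butanoate | CC[C@H](C(=O)OC)[C@H]1OC(=O)C(C)=C1O | intermediate
5 | methyl (2S)-2-[(2R)-4-methyl-5-oxo-3-(trifluoromethanesulfonyloxy)-2,5-dihydrofuran-2-yl]butanoate | CC[C@H](C(=O)OC)[C@H]1OC(=O)C(C)=C1OS(=O)(=O)C(F)(F)F | intermediate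
6 | 3-(4,4,5,5-tetramethyl-1,3,2-dioxaborolan-2-yl)-1-[tri(propan-2-yl)silyl]-1H-pyrrole | CC(C)[Si](C(C)C)(C(C)C)n1ccc(c1)B1OC(C)(C)C(C)(C)O1 | starting material
7 | methyl (2S)-2-[(2R)-4-methyl-5-oxo-3-{1-[tri(propan-2-yl)silyl]-1H-pyrrol-3-yl}-2,5-dihydrofuran-2-yl]butanoate | CC[C@H](C(=O)OC)[C@H]1OC(=O)C(C)=C1c1ccn(c1)[Si](C(C)C)(C(C)C)C(C)C | intermediate
8 | methyl (2S)-2-[(2S,3S,4S)-4-methyl-5-oxo-3-{1-[tri(propan-2-yl)silyl]-1H-pyrrol-3-yl}oxolan-2-yl]butanoate (all-cis lactone) | CC[C@H](C(=O)OC)[C@H]1OC(=O)[C@@H](C)[C@H]1c1ccn(c1)[Si](C(C)C)(C(C)C)C(C)C | intermediate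
9 | (2S)-2-[(2S,3S,4S)-4-methyl-5-oxo-3-{1-[tri(propan-2-yl)silyl]-1H-pyrrol-3-yl}oxolan-2-yl]butanoic acid | CC[C@H](C(=O)O)[C@H]1OC(=O)[C@@H](C)[C@H]1c1ccn(c1)[Si](C(C)C)(C(C)C)C(C)C | intermediate
10 | (4-chlorobutyl)zinc bromide | ClCCCC[Zn]Br | starting material
11 | (2S)-2-[(2S,3S,4S)-4-methyl-5-oxo-3-{1-[tri(propan-2-yl)silyl]-1H-pyrrol-3-yl}oxolan-2-yl]butanoyl chloride | CC[C@H](C(=O)Cl)[C@H]1OC(=O)[C@@H](C)[C@H]1c1ccn(c1)[Si](C(C)C)(C(C)C)C(C)C | intermediate
12 | (3S,4S,5S)-5-[(3S)-8-chloro-4-oxooctan-3-yl]-3-methyl-4-{1-[tri(propan-2-yl)silyl]-1H-pyrrol-3-yl}oxolan-2-one | CC[C@H](C(=O)CCCCCl)[C@H]1OC(=O)[C@@H](C)[C@H]1c1ccn(c1)[Si](C(C)C)(C(C)C)C(C)C | intermediate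
13 | (3S,4S,5S)-5-[(3S)-8-chloro-4-oxooctan-3-yl]-3-methyl-4-(1H-pyrrol-3-yl)oxolan-2-one | CC[C@H](C(=O)CCCCCl)[C@H]1OC(=O)[C@@H](C)[C@H]1c1cc[nH]c1 | intermediate
14 | tertiary carbinol: compound 15 carrying OH in place of H at C9 (both C9 epimers; C10 to C13 as in 15) | CC[C@H]1[C@H]2OC(=O)[C@@H](C)[C@H]2c2cc[nH]c2C1(O)CCCCCl | intermediate
15 | (9S,10R,11R,12S,13S)-9-(4-chlorobutyl)-10-ethyl-13-methyl N4-H tricyclic lactone: pyrrole (C2–H, C3–H) fused at C1–C9a to cyclohexane C9–C12, γ-lactone O–C14(=O)–C13–C12 cis-fused on C11/C12, all ring hydrogens cis | CC[C@H]1[C@H]2OC(=O)[C@@H](C)[C@H]2c2cc[nH]c2[C@H]1CCCCCl | intermediate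
16 | (9S,10R,11R,12S,13S)-tetracyclic core: 15 with the butyl chain closed onto N4 (azepine), C3–H free | CC[C@H]1[C@H]2OC(=O)[C@@H](C)[C@H]2c2ccn3c2[C@H]1CCCC3 | intermediate
17 | (3S)-3-methyloxolane-2,5-dione [(S)-methylsuccinic anhydride] | O=C1C[C@H](C)C(=O)O1 | starting material
18 | (2S)-2-methyl-4-oxo-4-[(9S,10R,11R,12S,13S)-core-3-yl]butanoic acid (20S keto acid) | CC[C@H]1[C@H]2OC(=O)[C@@H](C)[C@H]2c2cc(C(=O)C[C@H](C)C(=O)O)n3c2[C@H]1CCCC3 | intermediate
19 | tert-butyl (2S)-2-methyl-4-oxo-4-[(9S,10R,11R,12S,13S)-core-3-yl]butanoate | CC[C@H]1[C@H]2OC(=O)[C@@H](C)[C@H]2c2cc(C(=O)C[C@H](C)C(=O)OC(C)(C)C)n3c2[C@H]1CCCC3 | intermediate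
20 | tert-butyl (2S,4RS)-4-hydroxy-2-methyl-4-[(9S,10R,11R,12S,13S)-core-3-yl]butanoate (C18 epimers) | CC[C@H]1[C@H]2OC(=O)[C@@H](C)[C@H]2c2cc(C(O)C[C@H](C)C(=O)OC(C)(C)C)n3c2[C@H]1CCCC3 | intermediate
21 | Epibisdehydroneotuberostemonine J (9S,10R,11R,12S,13S,18R,20S) | CC[C@H]1[C@H]2OC(=O)[C@@H](C)[C@H]2c2cc([C@H]3C[C@H](C)C(=O)O3)n3c2[C@H]1CCCC3 | target

**Count and risks**
Total steps: 13. Longest linear sequence: 13 (from compound 1). Stereocentres: C11 from 1, C10 in step 1, C12 and C13 in step 5, C9 in step 8, C20 from 17, C18 in step 13.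

Three steps most likely to fail:

1. Step 13 (the proposed new method). The C20 centre may bias the ring closure against the catalyst, the product lactone may re-ionise and drift towards the cis/trans equilibrium, and the expelled tert-butyl cation could alkylate C2. The fallback uses known chemistry and sets out from 19. The ketone is reduced under reagent control by Corey–Bakshi–Shibata reduction, using (S)-1-methyl-3,3-diphenyl-tetrahydro-1H,3H-pyrrolo[1,2-c][1,3,2]oxazaborole and catecholborane in toluene at −78 °C. This gives the single carbinol tert-butyl (2S,4R)-4-hydroxy-2-methyl-4-[(9S,10R,11R,12S,13S)-core-3-yl]butanoate F4. Without exposure to acid, NaH in THF at 0 °C then lets the alkoxide displace tert-butoxide at the ester carbonyl, so C18 is retained. The fallback comes back at 21.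

2. Step 8. The azafulvenium ion may lose H10 to give the 9,10-alkene, whose allylic lactone can ionise and aromatise; the pyrrole may be over-reduced; closure at the other pyrrole β-carbon is possible. The fallback sets out from 12 and separates ring closure from reduction. After HF·pyridine desilylation, pyridinium p-toluenesulfonate in toluene at 60 °C effects Friedel–Crafts cyclodehydration to the vinylpyrrole 9-(4-chlorobutyl)-10-ethyl-9,10-didehydro N4-H tricyclic lactone F1. Neutral hydrogenation (H2, palladium on carbon, EtOAc) then adds hydrogen from the face opposite the cis-fused lactone. It comes back at 15.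

3. Step 10. The pyrrole may open the anhydride at the wrong carbonyl, giving the constitutional isomer, and the electron-rich core may not tolerate the Lewis acid. The fallback sets out from 17 (with 16) and fixes the regiochemistry on the cheap fragment first. Dimethylamine in THF opens 17 at the unhindered carbonyl to (2S)-4-(dimethylamino)-2-methyl-4-oxobutanoic acid F2, which is purified by crystallisation. tert-Butyl 2,2,2-trichloroacetimidate converts it into tert-butyl (2S)-4-(dimethylamino)-2-methyl-4-oxobutanoate F3. Vilsmeier–Haack acylation of 16 with F3 and POCl3 in ClCH2CH2Cl, followed by aqueous CH3CO2Na hydrolysis of the iminium salt, gives the keto ester directly. It comes back at 19, so step 11 is skipped.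

Further compounds
F1 | step 8 | 9-(4-chlorobutyl)-10-ethyl-9,10-didehydro N4-H tricyclic lactone (lactone centres C11, C12, C13 as in 15) | CCC=1[C@H]2OC(=O)[C@@H](C)[C@H]2c2cc[nH]c2C=1CCCCCl
F2 | step 10 | (2S)-4-(dimethylamino)-2-methyl-4-oxobutanoic acid | CN(C)C(=O)C[C@H](C)C(=O)O
F3 | step 10 | tert-butyl (2S)-4-(dimethylamino)-2-methyl-4-oxobutanoate | CN(C)C(=O)C[C@H](C)C(=O)OC(C)(C)C
F4 | step 13 | tert-butyl (2S,4R)-4-hydroxy-2-methyl-4-[(9S,10R,11R,12S,13S)-core-3-yl]butanoate | CC[C@H]1[C@H]2OC(=O)[C@@H](C)[C@H]2c2cc([C@H](O)C[C@H](C)C(=O)OC(C)(C)C)n3c2[C@H]1CCCC3
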